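The flavanone is cut so that ring C is made first and ring A last. The six ring-C atoms O1, C2, C3, C4, C4a and C8a coincide with the C=O of the ring-B aldehyde plus the four-carbon backbone of an acetoacetate-derived 1,3-dioxygenated diene, the future C8a being the lactone carbonyl. One catalytic asymmetric hetero-Diels–Alder reaction therefore forms C2–C3 and O1–C8a, closes the ring and sets (S)-C2. Its precursor is simply the silyl-protected 3-hydroxy-4,5-dimethoxybenzaldehyde. A geranylated acetoacetate dianion then adds to C8a, acid transposes the enol ether to the C4 ketone, and a Claisen closure C4a–C5 aromatises ring A with the geranyl group locked at C6.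

Key step: step 4

Remark on the chemistry (assumption): Si-face attack with the (S)-binaphtholate is assumed by analogy with other BINOL–titanium additions to aldehydes. If the sense proves opposite, (R)-BINOL is used.
Remark on the chemistry (numbering and descriptors): flavanone numbering is used for all intermediates. C2 stays (S) throughout because O > aryl > CH2 > H holds in every compound. The centre alpha to the ester in 9, 11, 12 and 13 is left unassigned because it becomes sp2 in ring A.
Remark on the chemistry (protecting group): the ring-B phenol is carried as a TIPS ether. It does not chelate titanium, it is inert to the dianion and to DBU, and it leaves under buffered fluoride. An acetal group would need acid while the geranyl chain sits between two phenols, with a risk of chroman formation.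

Step 1
Reactants: 1 3-hydroxy-4,5-dimethoxybenzaldehyde
Product: 2 3,4-dimethoxy-5-(triisopropylsilyloxy)benzaldehyde
Conditions: TIPSCl, imidazole, DMF, rt
Reagents that add atoms: triisopropylsilyl chloride, CC(C)[Si](Cl)(C(C)C)C(C)C
Why: Imidazole-promoted O-silylation of a phenol is routine, the aldehyde is inert and no stereocentre is involved.

Step 2
Reactants: 3 methyl acetoacetate
Product: 4 methyl (E)-3-methoxybut-2-enoate
Conditions: HC(OMe)3, cat. H2SO4, MeOH, rt, then distillation
Reagents that add atoms: trimethyl orthoformate, COC(OC)OC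
Why: Acid-catalysed ketalisation of the ketone followed by loss of methanol (enol ether formation) should give the conjugated, thermodynamically preferred (E)-beta-methoxy enoate.

Step 3
Reactants: 4 methyl (E)-3-methoxybut-2-enoate
Product: 5 Brassard's diene, 1,3-dimethoxy-1-(trimethylsilyloxy)buta-1,3-diene
Conditions: LDA (commercial solution), THF, −78 °C; TMSCl, −78 °C → rt; distillation
Reagents that add atoms: chlorotrimethylsilane, C[Si](C)(C)Cl
Why: Kinetic gamma-deprotonation of the beta-methoxy enoate and O-silylation of the lithium dienolate (silyl ketene acetal formation) is the standard entry to this diene, and its ketene-acetal geometry has no bearing on the product.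

Step 4
Reactants: 2 3,4-dimethoxy-5-(triisopropylsilyloxy)benzaldehyde; 5 Brassard's diene
Product: 7 (6S)-4-methoxy-6-[3,4-dimethoxy-5-(triisopropylsilyloxy)phenyl]-5,6-dihydro-2H-pyran-2-one, via orthoester cycloadduct 6 (not isolated)
Conditions: (S)-BINOL/Ti(OiPr)4 (1:1, 10 mol %), 4 Å MS, toluene, 0 °C → rt; then cat. TFA, CH2Cl2, 0 °C
Reagents that add atoms: none
Why: The binaphtholate–titanium Lewis acid binds the aldehyde oxygen, the unsubstituted CH2 terminus of 5 (the vinylogous ketene-acetal position with the largest HOMO coefficient) attacks the carbonyl carbon and the aldehyde oxygen closes on the ketene-acetal carbon, concertedly or as a vinylogous Mukaiyama aldol followed by cyclisation; orthoester 6 then expels TMSOMe, and TFA converts any open-chain (E)-delta-oxy enoate, whose chain is cis to the ester, into the same lactone. The closest known reaction type is this very one, the catalytic asymmetric hetero-Diels–Alder reaction of Brassard's diene with non-enolisable aromatic aldehydes. The one ring is closed in the [4+2] mode (6-exo-trig lactonisation in the stepwise variant), which creates C2–C3 and O1–C8a. C2 is the only new stereocentre kept in 7 and is controlled by the ligand alone: the (S)-binaphtholate should leave the Si face of the bound aldehyde open, which gives (S). Regioselectivity follows from the polarisation of the diene, chemoselectivity from the absence of enolisable hydrogens, and reactivity is retained because the 4-methoxy group is twisted out of conjugation by its two ortho neighbours. The bulky TIPS ether offers titanium no second, chelating site, so a single binding mode of the aldehyde is expected.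

Step 5
Reactants: 3 methyl acetoacetate; 8 geranyl bromide
Product: 9 methyl (4E)-2-acetyl-5,9-dimethyldeca-4,8-dienoate (methyl 2-geranylacetoacetate, racemic)
Conditions: NaH, THF, 0 °C; 8, 0 °C → rt (3 in 1.5-fold excess)
Reagents that add atoms: none
Why: SN2 C-alkylation of a beta-keto ester sodium enolate with a primary allylic bromide (acetoacetic ester alkylation) retains the (E)-alkene, and the excess of 3 limits dialkylation.

Step 6
Reactants: 9 methyl 2-geranylacetoacetate; 7 (6S)-lactone
Product: 12 methyl (4E)-2-{[(2S)-2-[3,4-dimethoxy-5-(triisopropylsilyloxy)phenyl]-4-oxo-3,4-dihydro-2H-pyran-6-yl]acetyl}-5,9-dimethyldeca-4,8-dienoate, via dilithio dianion 10 (not isolated), via lactol 11 (not isolated)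
Conditions: 9 (2.5 equiv), LDA (5.1 equiv), THF, 0 °C; 7, −78 → −30 °C; then 1 M aq HCl, THF, 0 °C → rt
Reagents that add atoms: water, O
Why: The terminal carbanion of the acetoacetate dianion should add 1,2 to the lactone carbonyl (Claisen-type acylation of a 1,3-dicarbonyl dianion by a lactone, as known for carbon nucleophiles on 4-alkoxy-5,6-dihydropyran-2-ones), and dilute acid then ionises the doubly oxygen-stabilised lactol and hydrolyses the methyl enol ether in a Stork–Danheiser-type transposition that never touches the C2–O1 bond, so the (S) centre is kept.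

Step 7
Reactants: 12 dihydropyranone keto ester
Product: 14 (2S)-6-geranyl-5,7-dihydroxy-2-[3,4-dimethoxy-5-(triisopropylsilyloxy)phenyl]chroman-4-one, via keto tautomer 13 (not isolated)
Conditions: DBU (3 equiv), toluene, rt → 45 °C; AcOH quench at 0 °C
Reagents that add atoms: none
Why: DBU removes the most acidic C8–H (between the C7 ketone and the vinylogous ester), and the dienolate acylates at its alpha carbon C4a with the still un-enolised methyl ester in a 6-(enolendo)-exo-trig Dieckmann-type closure, the biomimetic Claisen cyclisation known for 3,5,7-tricarbonyl esters, while the geranyl group on C6 blocks the competing aldol aromatisation and the charge parked on the C4 oxygen lowers the C3–H acidity, so retro-oxa-Michael racemisation of C2 should stay slow.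

Step 8
Reactants: 14 TIPS-protected flavanone
Product: 15 (2S)-6-[(2E)-3,7-dimethylocta-2,6-dienyl]-5,7-dihydroxy-2-(3-hydroxy-4,5-dimethoxyphenyl)chroman-4-one (CNP0228243.1)
Conditions: TBAF, AcOH (1:1.2), THF, 0 °C
Reagents that add atoms: none
Why: Fluoride-mediated desilylation cleaves the aryl silyl ether fast, the acetic acid buffer keeps the medium below the basicity at which flavanones open to chalcones, and the geranyl alkenes and the ring-A phenols are untouched.

Compound list
1 | 3-hydroxy-4,5-dimethoxybenzaldehyde | COc1cc(C=O)cc(O)c1OC | starting material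
2 | 3,4-dimethoxy-5-(triisopropylsilyloxy)benzaldehyde | COc1cc(C=O)cc(O[Si](C(C)C)(C(C)C)C(C)C)c1OC | intermediate
3 | methyl acetoacetate | CC(=O)CC(=O)OC | starting material
4 | methyl (E)-3-methoxybut-2-enoate | CO/C(C)=C/C(=O)OC | intermediate
5 | Brassard's diene, 1,3-dimethoxy-1-(trimethylsilyloxy)buta-1,3-diene | C=C(OC)C=C(OC)O[Si](C)(C)C | intermediate
6 | (6S)-2,4-dimethoxy-6-[3,4-dimethoxy-5-(triisopropylsilyloxy)phenyl]-2-(trimethylsilyloxy)-5,6-dihydro-2H-pyran (orthoester cycloadduct, orthoester carbon unassigned) | COc1cc([C@@H]2CC(OC)=CC(OC)(O[Si](C)(C)C)O2)cc(O[Si](C(C)C)(C(C)C)C(C)C)c1OC | intermediate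
7 | (6S)-4-methoxy-6-[3,4-dimethoxy-5-(triisopropylsilyloxy)phenyl]-5,6-dihydro-2H-pyran-2-one | COc1cc([C@@H]2CC(OC)=CC(=O)O2)cc(O[Si](C(C)C)(C(C)C)C(C)C)c1OC | intermediate
8 | geranyl bromide | BrC/C=C(\C)CCC=C(C)C | starting material
9 | methyl (4E)-2-acetyl-5,9-dimethyldeca-4,8-dienoate | COC(=O)C(C/C=C(\C)CCC=C(C)C)C(C)=O | intermediate
10 | dilithio dianion (1,3-bis-enolate) of 9 | [Li+].[Li+].C=C([O-])C(C/C=C(\C)CCC=C(C)C)=C([O-])OC | intermediate
11 | methyl (4E)-2-{[(6S)-2-hydroxy-4-methoxy-6-[3,4-dimethoxy-5-(triisopropylsilyloxy)phenyl]-5,6-dihydro-2H-pyran-2-yl]acetyl}-5,9-dimethyldeca-4,8-dienoate (lactol) | COc1cc([C@@H]2CC(OC)=CC(O)(CC(=O)C(C/C=C(\C)CCC=C(C)C)C(=O)OC)O2)cc(O[Si](C(C)C)(C(C)C)C(C)C)c1OC | intermediate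
12 | methyl (4E)-2-{[(2S)-2-[3,4-dimethoxy-5-(triisopropylsilyloxy)phenyl]-4-oxo-3,4-dihydro-2H-pyran-6-yl]acetyl}-5,9-dimethyldeca-4,8-dienoate | COc1cc([C@@H]2CC(=O)C=C(CC(=O)C(C/C=C(\C)CCC=C(C)C)C(=O)OC)O2)cc(O[Si](C(C)C)(C(C)C)C(C)C)c1OC | intermediate
13 | (2S)-6-geranyl-2-[3,4-dimethoxy-5-(triisopropylsilyloxy)phenyl]-2,3-dihydro-4aH-chromene-4,5,7(6H)-trione (keto tautomer of 14) | COc1cc([C@@H]2CC(=O)C3C(=O)C(C/C=C(\C)CCC=C(C)C)C(=O)C=C3O2)cc(O[Si](C(C)C)(C(C)C)C(C)C)c1OC | intermediate
14 | (2S)-6-geranyl-5,7-dihydroxy-2-[3,4-dimethoxy-5-(triisopropylsilyloxy)phenyl]chroman-4-one | COc1cc([C@@H]2CC(=O)c3c(cc(O)c(C/C=C(\C)CCC=C(C)C)c3O)O2)cc(O[Si](C(C)C)(C(C)C)C(C)C)c1OC | intermediate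
15 | (2S)-6-[(2E)-3,7-dimethylocta-2,6-dienyl]-5,7-dihydroxy-2-(3-hydroxy-4,5-dimethoxyphenyl)chroman-4-one | COc1cc([C@@H]2CC(=O)c3c(cc(O)c(C/C=C(\C)CCC=C(C)C)c3O)O2)cc(O)c1OC | target

Total step count: 8.
Longest linear sequence: 6 steps (3 → 4 → 5 → 7 → 12 → 14 → 15, that is steps 2, 3, 4, 6, 7 and 8).

Steps most likely to fail

1. Step 6.
- Risk: the strongly basic dianion may remove a C3 proton of the lactone instead of adding to C8a. That would trigger beta-elimination of the carboxylate, with ring opening and loss of the C2 centre. The dianion may also attack C4 in an addition–elimination mode.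
- Fallback: it sets out from 7 and comes back at 12.
- The lactone is opened without strong base by MeNH(OMe)·HCl/AlMe3 (CH2Cl2, 0 °C). This gives (2E,5S)-5-hydroxy-N,3-dimethoxy-N-methyl-5-[3,4-dimethoxy-5-(triisopropylsilyloxy)phenyl]pent-2-enamide F1.
- The carbinol is capped (TESCl, imidazole) to the triethylsilyl ether F2, in which the C2 oxygen is no longer a leaving group of carboxylate quality.
- Dianion 10 is acylated by this Weinreb amide, whose chelated tetrahedral intermediate stops over-addition, to give the open-chain enol-ether keto ester F3.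
- 1 M HCl in THF then removes the TES group. The freed alcohol closes on C8a to lactol 11, and the transposition of step 6 gives 12.

2. Step 7.
- Risk: if C-acylation at C4a is slow, base-induced retro-oxa-Michael opening of ring C can compete. That would erode the enantiomeric purity and allow reclosure on the wrong phenol.
- Fallback: it sets out from 7 and comes back at 14, and it replaces the anionic condensation by a neutral thermal ring closure.
- tert-Butyl acetoacetate is alkylated with 8 (NaH, THF) to tert-butyl 2-geranylacetoacetate F4.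
- Its dilithio dianion F5 (LDA, THF) is added to 7. The tert-butyl lactol F6 is transposed with dilute acid as in step 6 to the tert-butyl ester dihydropyranone F7.
- In refluxing toluene F7 should lose tert-butanol to give the alpha-geranyl acylketene F8.
- The ketene carbon of F8 is captured by C4a in a 6π electrocyclisation of its enol form, the closing event of dienylketene benzannulations. Tautomerisation then gives 14 without any base.

3. Step 4.
- Risk: facial selectivity or turnover may be insufficient with this electron-rich aldehyde, and the moisture-sensitive diene may be consumed by hydrolysis.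
- Fallback: it sets out from 2 and comes back at 7. It separates C–C bond formation from ring closure and activates the nucleophile instead of the aldehyde.
- 2,2,6-Trimethyl-4H-1,3-dioxin-4-one is converted (LDA, TMSCl) into the dioxinone silyl dienolate F9.
- F9 undergoes a catalytic asymmetric vinylogous Mukaiyama aldol with 2 through a chiral copper dienolate (Cu(OTf)2, the Tol-BINAP antipode that delivers the (S)-carbinol, Bu4N[Ph3SiF2], THF, −78 °C; acidic work-up). This gives the (S)-hydroxyethyl dioxinone F10.
- Heating F10 in toluene expels acetone and lactonises to the (6S)-pyran-2,4-dione F11.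
- O-Methylation of F11 (Me2SO4, K2CO3, acetone) gives 7.

Further compounds
F1 | step 6 | (2E,5S)-5-hydroxy-N,3-dimethoxy-N-methyl-5-[3,4-dimethoxy-5-(triisopropylsilyloxy)phenyl]pent-2-enamide | COc1cc([C@@H](O)C/C(OC)=C\C(=O)N(C)OC)cc(O[Si](C(C)C)(C(C)C)C(C)C)c1OC
F2 | step 6 | (2E,5S)-N,3-dimethoxy-N-methyl-5-[3,4-dimethoxy-5-(triisopropylsilyloxy)phenyl]-5-(triethylsilyloxy)pent-2-enamide | COc1cc([C@@H](O[Si](CC)(CC)CC)C/C(OC)=C\C(=O)N(C)OC)cc(O[Si](C(C)C)(C(C)C)C(C)C)c1OC
F3 | step 6 | methyl (4E)-2-[(4E,7S)-5-methoxy-3-oxo-7-[3,4-dimethoxy-5-(triisopropylsilyloxy)phenyl]-7-(triethylsilyloxy)hept-4-enoyl]-5,9-dimethyldeca-4,8-dienoate | COc1cc([C@@H](O[Si](CC)(CC)CC)C/C(OC)=C\C(=O)CC(=O)C(C/C=C(\C)CCC=C(C)C)C(=O)OC)cc(O[Si](C(C)C)(C(C)C)C(C)C)c1OC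
F4 | step 7 | tert-butyl (4E)-2-acetyl-5,9-dimethyldeca-4,8-dienoate | CC(=O)C(C/C=C(\C)CCC=C(C)C)C(=O)OC(C)(C)C
F5 | step 7 | dilithio dianion of F4 | [Li+].[Li+].C=C([O-])C(C/C=C(\C)CCC=C(C)C)=C([O-])OC(C)(C)C
F6 | step 7 | tert-butyl ester analogue of lactol 11 | COc1cc([C@@H]2CC(OC)=CC(O)(CC(=O)C(C/C=C(\C)CCC=C(C)C)C(=O)OC(C)(C)C)O2)cc(O[Si](C(C)C)(C(C)C)C(C)C)c1OC
F7 | step 7 | tert-butyl ester analogue of dihydropyranone 12 | COc1cc([C@@H]2CC(=O)C=C(CC(=O)C(C/C=C(\C)CCC=C(C)C)C(=O)OC(C)(C)C)O2)cc(O[Si](C(C)C)(C(C)C)C(C)C)c1OC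
F8 | step 7 | alpha-geranyl acylketene derived from F7 | COc1cc([C@@H]2CC(=O)C=C(CC(=O)C(C/C=C(\C)CCC=C(C)C)=C=O)O2)cc(O[Si](C(C)C)(C(C)C)C(C)C)c1OC
F9 | step 4 | 2,2-dimethyl-6-methylidene-4-(trimethylsilyloxy)-6H-1,3-dioxine | C=C1C=C(O[Si](C)(C)C)OC(C)(C)O1
F10 | step 4 | 6-{(2S)-2-hydroxy-2-[3,4-dimethoxy-5-(triisopropylsilyloxy)phenyl]ethyl}-2,2-dimethyl-4H-1,3-dioxin-4-one | COc1cc([C@@H](O)CC2=CC(=O)OC(C)(C)O2)cc(O[Si](C(C)C)(C(C)C)C(C)C)c1OC
F11 | step 4 | (6S)-6-[3,4-dimethoxy-5-(triisopropylsilyloxy)phenyl]dihydro-2H-pyran-2,4(3H)-dione | COc1cc([C@@H]2CC(=O)CC(=O)O2)cc(O[Si](C(C)C)(C(C)C)C(C)C)c1OC
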